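In terpenoid numbering (ring B C5–C10, acetate at C6, methyls at C4/C8/C10, spiro carbon C13), the carbocycle C8–C9–C11–C12–C13–C14 (ring C) is disconnected at C8–C14. The C6 oxygen, carried as a ketone conjugated to C7=C8, makes C8 a radical acceptor; C14 sits on the finished spiro-ether carbon C13 as CH2CO2H. Visible-light decarboxylation gives the C14 radical, which adds 6-exo to C8: one operation closes ring C, sets the quaternary C8 methyl stereocentre and leaves the C6 carbonyl for the acetate. The precursor is a seco acid: an ent-drimane-type 7-en-6-one whose C9 ethylene arm ends at C13 of the preformed oxabicyclo[3.2.1]octane.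

Key step: step 14

Remark on locants: C1–C14 are terpenoid locants for rings A–C; the 6-oxabicyclo[3.2.1]octane carries primed locants C1′ (bridgehead on C13), C2′ (CH2), C3′ (C=O), C4′ (CHMe), C5′ (OCH bridgehead) and C8′ (CHOH), with C13 = C7′; the same locants are used for the open precursors. "ent" means the enantiomer of the sclareol-derived series.
Assumption: step 2 calls for the catalyst antipode that gives 3, and the antipode named in step 8 is taken to give the absolute configurations drawn; if the sense of induction proves opposite, the mirror-image catalyst is used.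

Step 1
Reactants: 1 (2E,6E)-farnesyl bromide
Product: 2 (4E,8E)-5,9,13-trimethyltetradeca-4,8,12-trienoic acid (farnesylacetic acid)
Conditions: AcOH, LDA (2.2 equiv), THF–HMPA, 0 °C; then 1, −78 °C → rt; aq. HCl
Reagents that add atoms: acetic acid, CC(=O)O
Why: SN2 alkylation of the acetic acid dianion by the primary allylic bromide should give the homologated acid with both E alkenes untouched.

Step 2
Reactants: 2 farnesylacetic acid
Product: 3 ent-ambreinolide (trans-decalin δ-lactone C8–O–C13(=O)–C12–C11–C9)
Conditions: confined chiral IDPi Brønsted acid (5 mol %), (CF3)3COH/CH2Cl2, −40 °C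
Reagents that add atoms: none
Why: Catalytic asymmetric proton-initiated polyene cyclization (chair–chair folding of the E,E-triene, anti addition across each alkene, carboxylic acid as terminator) should set C5, C10, C9 and C8 relative to one another (trans-decalin, equatorial C8–O, 8-Me and 10-Me syn-axial), while the chiral acid selects the ent series.

Step 3
Reactants: 3 ent-ambreinolide
Product: 4 hydroxy Weinreb amide (C8 tertiary alcohol; C9–CH2CH2–C(=O)N(OMe)Me)
Conditions: MeNH(OMe)·HCl, i-PrMgCl, THF, −20 → 0 °C
Reagents that add atoms: N,O-dimethylhydroxylamine hydrochloride, CNOC.Cl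
Why: Aminolysis of the lactone by the chloromagnesium amide (Weinreb amide formation) opens the temporary ring without touching a stereocentre.

Step 4
Reactants: 4 hydroxy Weinreb amide
Product: 5 8(17)-methylene Weinreb amide
Conditions: SOCl2, pyridine, CH2Cl2, −78 °C
Reagents that add atoms: none
Why: E2 dehydration of the tertiary chlorosulfite should give the exocyclic alkene, because the equatorial leaving group has only methyl hydrogens antiperiplanar (any Δ7 isomer formed alongside converges in step 5).

Step 5
Reactants: 5 8(17)-methylene Weinreb amide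
Product: 6 Δ7 Weinreb amide (C7=C8 trisubstituted, 9-H retained)
Conditions: Co(salen-tBu,tBu)Cl (cat.), PhSiH3 (cat.), PhH, rt
Reagents that add atoms: none
Why: Cobalt-hydride (MHAT) alkene isomerization by one position should give the Δ7 alkene, because the tertiary C8 radical returns a hydrogen atom from the accessible C7 methylene and not from C9–H, which is flanked by two quaternary carbons.

Step 6
Reactants: 6 Δ7 Weinreb amide
Product: 7 vinyl ketone, 1-(ent-drim-7-en-11-yl)but-3-en-2-one (C9–C11H2–C12H2–C13(=O)–CH=CH2)
Conditions: CH2=CHMgBr, THF, −78 → 0 °C; cold aq. HCl quench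
Reagents that add atoms: vinylmagnesium bromide, C=C[Mg]Br
Why: Weinreb ketone synthesis, in which the chelated tetrahedral intermediate prevents over-addition and the acidic quench prevents aza-Michael addition of the released amine.

Step 7
Reactants: 8 3-methylbut-2-enal (prenal)
Product: 10 (1E)-1-(methoxymethoxy)-3-methylbuta-1,3-diene, via potassium dienolate 9 (not isolated)
Conditions: KHMDS, THF–HMPA, −78 °C; then MOMCl
Reagents that add atoms: chloromethyl methyl ether, COCCl
Why: γ-Deprotonation of the s-trans enal gives the (E)-dienolate, and the hard chloromethyl ether should alkylate it on oxygen in the polar medium (enol ether formation).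

Step 8
Reactants: 7 vinyl ketone; 10 (1E)-1-(methoxymethoxy)-3-methylbuta-1,3-diene
Product: 11 Diels–Alder adduct, C13 ketone bearing the ring C1′H–C2′H2–C3′H2–C4′(Me)=C5′H–C8′H(OMOM) with C1′–acyl and C8′–OMOM cis
Conditions: (2S,5S)-5-benzyl-3-methyl-2-(5-methylfuran-2-yl)imidazolidin-4-one·HClO4 (20 mol %), H2O/EtOH, 0 °C
Reagents that add atoms: none
Why: Iminium-catalysed enantioselective Diels–Alder reaction, in which the 1-alkoxy-3-methyl diene gives the "ortho" regiochemistry (C8′–C1′ and C3′–C2′ bonds), the endo transition state makes C1′ and C8′ cis, and the catalyst shields one iminium face and so sets their absolute configuration (the decalin stereocentres are remote, and a minor diastereomer is separable).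

Step 9
Reactants: 11 Diels–Alder adduct
Product: 12 aldol adduct, C13 tertiary alcohol carrying C14H2–CO2Me
Conditions: 11, MgBr2·OEt2, CH2Cl2, −78 °C; then LiCH2CO2Me (MeOAc, LDA, Et2O), −78 °C; aq. NH4Cl
Reagents that add atoms: methyl acetate, COC(C)=O
Why: Cram-chelate (1,3-) controlled acetate aldol addition, in which Mg(II) bridges the C13 carbonyl and the C8′ MOM ether and the enolate adds to the chelate face anti to the ring methylene C2′, which sets C13 with C14 anti to C2′ and the C13 oxygen syn to C8′.

Step 10
Reactants: 12 aldol adduct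
Product: 13 bis-enone (ring B 7-en-6-one; cyclohex-4′-en-3′-one)
Conditions: Rh2(cap)4 (1 mol %), t-BuOOH (70% aq., excess), DCE, 40 °C
Reagents that add atoms: tert-butyl hydroperoxide, CC(C)(C)OO
Why: Dirhodium caprolactamate/t-BuOOH allylic C–H oxidation (peroxyl-radical hydrogen abstraction, mixed peroxide, Kornblum–DeLaMare collapse) should convert the two ring methylenes next to the methyl-bearing alkene carbons (C6 and C3′) into enone carbonyls, since C8′–H is deactivated by its oxygen and C9–H is shielded.

Step 11
Reactants: 13 bis-enone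
Product: 14 spiro ether, 6′-oxabicyclo[3.2.1]octan-3′-one with C13 bearing CH2CO2Me and the C12 chain
Conditions: DBU, CH2Cl2, rt
Reagents that add atoms: none
Why: Intramolecular oxa-Michael addition (5-exo-trig) of the tertiary C13 hydroxyl to C5′ can occur only on the face of the C1′ substituent, which makes C5′–O cis to C1′–C13 and to C8′–OMOM, and reversible protonation at C4′ should leave the methyl equatorial.

Step 12
Reactants: 14 spiro ether
Product: 15 C3′ dioxolane of 14
Conditions: (TMSOCH2)2, TMSOTf (cat.), CH2Cl2, −78 → −30 °C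
Reagents that add atoms: 1,2-bis(trimethylsilyloxy)ethane, C[Si](C)(C)OCCO[Si](C)(C)C
Why: Noyori ketalization should take the saturated C3′ ketone and leave the hindered, conjugated C6 ketone.

Step 13
Reactants: 15 dioxolane ester
Product: 16 seco acid (C13–C14H2–CO2H)
Conditions: LiOH·H2O, THF/H2O, rt; then 1 M HCl to pH 4, 0 °C
Reagents that add atoms: lithium hydroxide, [Li+].[OH-]
Why: Saponification of the methyl ester, with a mild acidification that the MOM ether and the dioxolane should survive.

Step 14
Reactants: 16 seco acid
Product: 17 pentacyclic 6-ketone (ring C closed, 8-Me axial; 8′-OMOM, 3′-dioxolane)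
Conditions: Ir[dF(CF3)ppy]2(dtbbpy)PF6 (1 mol %), K2HPO4, DMF (0.005 M), 450 nm LEDs, rt
Reagents that add atoms: none
Why: Excited Ir(III) oxidises the carboxylate of 16, CO2 is lost, and the primary C14 radical on the spiro carbon adds to C8, the β-carbon of the C6(=O)–C7=C8 enone; the C7 α-keto radical is reduced by Ir(II) to the enolate and protonated, so the process is redox-neutral. The closest known reaction type is the photoredox decarboxylative radical conjugate addition (Giese reaction), here intramolecular. Ring C (C8–C9–C11–C12–C13–C14) closes in the 6-exo-trig mode, 7-endo attack at C7 being polarity-mismatched. The new quaternary stereocentre C8 is controlled by the trans-decalin: the chain hangs from the equatorial C9–C11 bond and reaches C8 through a chair-like transition state on the enone face anti to the axial C10 methyl, which gives the trans B/C fusion with the C8 methyl axial and syn to the C10 methyl. The step needs face selectivity at C8 and a cyclization faster than hydrogen transfer to, or reduction of, the radical; the rigid enone, the match of a nucleophilic alkyl radical with an electron-poor alkene, high dilution and the absence of any other acceptor (C3′ is masked as the dioxolane) should secure this.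

Step 15
Reactants: 17 pentacyclic 6-ketone
Product: 18 axial 6-alcohol
Conditions: NaBH4, MeOH, 0 °C
Reagents that add atoms: none
Why: Hydride should add to the C6 ketone from the face opposite the axial C4, C8 and C10 methyl groups, which gives the axial alcohol syn to the angular methyls as the target requires.

Step 16
Reactants: 18 axial 6-alcohol
Product: 19 6-acetate
Conditions: Ac2O, DMAP, pyridine, 60 °C
Reagents that add atoms: acetic anhydride, CC(=O)OC(C)=O
Why: DMAP-catalysed acetylation of the hindered axial alcohol, which is the only free hydroxyl.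

Step 17
Reactants: 19 6-acetate
Product: 20 target CNP0188572.2
Conditions: 3 M aq. HCl, THF, 40 °C
Reagents that add atoms: water, O
Why: Acid hydrolysis of the dioxolane and of the MOM acetal should release the C3′ ketone and the C8′ hydroxyl, while the hindered acetate survives and the C4′ methyl stays equatorial (thermodynamic position α to the ketone).

Compound list
1 | (2E,6E)-farnesyl bromide | CC(C)=CCC/C(C)=C/CC/C(C)=C/CBr | starting material
2 | (4E,8E)-5,9,13-trimethyltetradeca-4,8,12-trienoic acid (farnesylacetic acid) | CC(C)=CCC/C(C)=C/CC/C(C)=C/CCC(=O)O | intermediate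
3 | ent-ambreinolide (trans-decalin δ-lactone, C8–O equatorial, 8-Me/10-Me syn-axial) | C1C[C@]2(C)OC(=O)CC[C@H]2[C@]2(C)CCCC(C)(C)[C@@H]12 | intermediate
4 | hydroxy Weinreb amide (C8–OH; C9–CH2CH2–C(=O)N(OMe)Me) | C1C[C@](C)(O)[C@@H](CCC(=O)N(C)OC)[C@]2(C)CCCC(C)(C)[C@@H]12 | intermediate
5 | 8(17)-methylene Weinreb amide | C1CC(=C)[C@@H](CCC(=O)N(C)OC)[C@]2(C)CCCC(C)(C)[C@@H]12 | intermediate
6 | Δ7 Weinreb amide | C1C=C(C)[C@@H](CCC(=O)N(C)OC)[C@]2(C)CCCC(C)(C)[C@@H]12 | intermediate
7 | vinyl ketone, 1-(ent-drim-7-en-11-yl)but-3-en-2-one | C1C=C(C)[C@@H](CCC(=O)C=C)[C@]2(C)CCCC(C)(C)[C@@H]12 | intermediate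
8 | 3-methylbut-2-enal (prenal) | CC(C)=CC=O | starting material
9 | potassium (1E)-3-methylbuta-1,3-dien-1-olate | [K+].[O-]/C=C/C(C)=C | intermediate (not isolated)
10 | (1E)-1-(methoxymethoxy)-3-methylbuta-1,3-diene | COCO/C=C/C(C)=C | intermediate
11 | Diels–Alder adduct (C13 ketone; cis C1′-acyl/C8′-OMOM cyclohex-4′-ene) | C1C=C(C)[C@@H](CCC(=O)[C@@H]3CCC(C)=C[C@@H]3OCOC)[C@]2(C)CCCC(C)(C)[C@@H]12 | intermediate
12 | aldol adduct (C13 tertiary alcohol with CH2CO2Me) | C1C=C(C)[C@@H](CC[C@](O)(CC(=O)OC)[C@@H]3CCC(C)=C[C@@H]3OCOC)[C@]2(C)CCCC(C)(C)[C@@H]12 | intermediate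
13 | bis-enone (7-en-6-one; cyclohex-4′-en-3′-one) | O=C1C=C(C)[C@@H](CC[C@](O)(CC(=O)OC)[C@@H]3CC(=O)C(C)=C[C@@H]3OCOC)[C@]2(C)CCCC(C)(C)[C@@H]12 | intermediate
14 | spiro ether (6′-oxabicyclo[3.2.1]octan-3′-one; CH2CO2Me on C13 syn to C8′–OMOM) | O=C1C=C(C)[C@@H](CC[C@@]3(CC(=O)OC)O[C@@H]4[C@H](OCOC)[C@H]3CC(=O)[C@@H]4C)[C@]2(C)CCCC(C)(C)[C@@H]12 | intermediate
15 | C3′ dioxolane methyl ester | O=C1C=C(C)[C@@H](CC[C@@]3(CC(=O)OC)O[C@@H]4[C@H](OCOC)[C@H]3CC5(OCCO5)[C@@H]4C)[C@]2(C)CCCC(C)(C)[C@@H]12 | intermediate
16 | seco acid | O=C1C=C(C)[C@@H](CC[C@@]3(CC(=O)O)O[C@@H]4[C@H](OCOC)[C@H]3CC5(OCCO5)[C@@H]4C)[C@]2(C)CCCC(C)(C)[C@@H]12 | intermediate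
17 | pentacyclic 6-ketone (ring C closed; configuration of the target at C5, C8, C9, C10, C13 and the bicycle) | O=C1C[C@]2(C)C[C@]3(CC[C@H]2[C@]2(C)CCCC(C)(C)[C@@H]12)O[C@@H]1[C@H](OCOC)[C@H]3CC4(OCCO4)[C@@H]1C | intermediate
18 | axial 6-alcohol | O[C@H]1C[C@]2(C)C[C@]3(CC[C@H]2[C@]2(C)CCCC(C)(C)[C@@H]12)O[C@@H]1[C@H](OCOC)[C@H]3CC4(OCCO4)[C@@H]1C | intermediate
19 | 6-acetate (8′-OMOM, 3′-dioxolane) | CC(=O)O[C@H]1C[C@]2(C)C[C@]3(CC[C@H]2[C@]2(C)CCCC(C)(C)[C@@H]12)O[C@@H]1[C@H](OCOC)[C@H]3CC4(OCCO4)[C@@H]1C | intermediate
20 | CNP0188572.2 | CC(=O)O[C@H]1C[C@]2(C)C[C@]3(CC[C@H]2[C@]2(C)CCCC(C)(C)[C@@H]12)O[C@@H]1[C@H](O)[C@H]3CC(=O)[C@@H]1C | target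

Total step count: 17. Longest linear sequence: 16 steps (steps 1–6 and 8–17; step 7 is the one-step diene branch).

Steps most likely to fail

Step 14. The C14 radical may be intercepted before it cyclises, by 1,5-hydrogen transfer from the allylic C9–H or by premature reduction, or it may add to the enone face syn to the C10 methyl and give the cis B/C fusion. The fallback sets out from acid 16. Iododecarboxylation under Suárez conditions (PhI(OAc)2, I2, hν, PhH) should trap the same radical with iodine faster than it cyclises and give the primary iodide F1. Halogen-atom abstraction with (TMS)3SiH and Et3B/O2 in toluene at −78 °C then runs the 6-exo cyclization as a reductive chain process at low temperature, where face discrimination should be sharper and hydrogen transfer slower. It comes back to the route at ketone 17.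

Step 10. Two allylic methylenes must be oxidised at once, so over- or under-oxidation, oxygen delivery to the transposed terminus (C5′ instead of C3′) or attack at C8′–H may occur. The fallback separates the two oxidations and sets out from amide 6. CrO3/3,5-dimethylpyrazole (CH2Cl2, −20 °C), the classical reagent for drim-7-enes, should give the 7-en-6-one amide F2. Vinylmagnesium bromide at −78 °C, which should leave the flanked C6 ketone alone, gives the vinyl ketone F3. The Diels–Alder reaction with diene 10 under the conditions of step 8 gives the adduct F4, and the chelate-controlled aldol addition of step 9 gives the hydroxy ester F5. A single Rh2(cap)4/t-BuOOH oxidation of the only remaining allylic methylene (C3′) then comes back to the route at bis-enone 13.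

Step 9. Chelate control may be lost (Felkin-type addition giving the C13 epimer), the ester enolate may enolize the ketone, or the MOM ether may be lost by β-elimination.

Further compounds
F1 | step 14 | primary iodide (C13–CH2I seco enone) | O=C1C=C(C)[C@@H](CC[C@@]3(CI)O[C@@H]4[C@H](OCOC)[C@H]3CC5(OCCO5)[C@@H]4C)[C@]2(C)CCCC(C)(C)[C@@H]12
F2 | step 10 | 7-en-6-one Weinreb amide | O=C1C=C(C)[C@@H](CCC(=O)N(C)OC)[C@]2(C)CCCC(C)(C)[C@@H]12
F3 | step 10 | 7-en-6-one vinyl ketone | O=C1C=C(C)[C@@H](CCC(=O)C=C)[C@]2(C)CCCC(C)(C)[C@@H]12
F4 | step 10 | 7-en-6-one Diels–Alder adduct | O=C1C=C(C)[C@@H](CCC(=O)[C@@H]3CCC(C)=C[C@@H]3OCOC)[C@]2(C)CCCC(C)(C)[C@@H]12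
F5 | step 10 | 7-en-6-one aldol adduct (hydroxy ester) | O=C1C=C(C)[C@@H](CC[C@](O)(CC(=O)OC)[C@@H]3CCC(C)=C[C@@H]3OCOC)[C@]2(C)CCCC(C)(C)[C@@H]12
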